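All constants come from no measurement, and the outcome is calculated.

| setting | north-west | north | south-east | north-east |
|---|---|---|---|---|
| substrate | 0.50 M | 0.50 M | 0.50 M | 0.50 M (fed, over 5.00 min) |
| coupling partner | 0.750 M (fed, over 5.00 min) | 0.750 M | 0.750 M | 0.750 M |
| protic impurity | 0.0500 M | 0.0500 M | 0.0500 M | 0.0500 M |
| time | 10 min |  | 10 min | 10 min |
| remark | all but coupling partner at the start; coupling partner goes in evenly over 5.00 min, the run ends at 10 min | one stirred flow tank at steady state, fed with the mixture as stated, mean residence time 10 min | a closed flask charged with all of it at once and left for 10 min | all but substrate at the start; substrate goes in evenly over 5.00 min, the run ends at 10 min |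

    coupling partner + intermediate C → side product (k1 = 0.0039 M⁻¹ s⁻¹)
    coupling partner + intermediate B ⇌ intermediate D (K2 = 0.53 M⁻¹, k2 = 0.0063 M⁻¹ s⁻¹)
    intermediate B ⇌ intermediate C (K3 = 2.2, k3 = 0.16 s⁻¹)
    substrate + coupling partner → intermediate A (k4 = 0.028 M⁻¹ s⁻¹)
    coupling partner ⇌ dormant form (K5 = 0.94, k5 = 0.0013 s⁻¹)
    coupling partner + protic impurity → quenched reagent (k6 = 0.031 M⁻¹ s⁻¹)
    coupling partner + intermediate A → target (k7 = 0.022 M⁻¹ s⁻¹)
    intermediate A → intermediate B (k8 = 0.021 s⁻¹)

1. order of the set-ups by the amount of target at the outlet or at the end, in percent of the substrate put in, highest first (north-west / north / south-east / north-east)
2. amount of target at the outlet or at the end, in percent of the substrate put in, north-west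
3. amount of target at the outlet or at the end, in percent of the substrate put in, north
4. amount of target at the outlet or at the end, in percent of the substrate put in, south-east
5. amount of target at the outlet or at the end, in percent of the substrate put in, north-east

- the stated concentrations are those of everything mixed, before any reaction; amounts are the same in each set-up
- the feed brings no volume worth counting
- run time (north-west): 10 min

Read north-west, south-east and north-east at 10 min, and north, a stirred tank at steady state, at a mean residence time of the same length. That is 18.2 half-lives of intermediate A by its passage to intermediate B alone (0.55 min), so treat the target as the sum of many small splits. Intermediate A splits two ways: with coupling partner it gives target, by itself it gives intermediate B, and the scheme leads nothing back to it. Divide the rate constant of the passage by that of the coupling to get 0.955 M. Call this [coupling partner], at which the two paths take intermediate A equally, the crossing concentration. The share going to target, the selectivity, is [coupling partner] over [coupling partner] plus crossing concentration.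

Reckon south-east by hand. At the charge the share is 44.0%. Put that back in: each substrate then takes one partner to become intermediate A and a further 44.0% to become target, so the substrate claims 0.720 M and leaves 0.0300 M of the charge. Let [coupling partner] therefore fall from the charge towards zero, with a mean of half the charge, 0.375 M. Go round again: the share drops to 28.2%, and that is the first number to commit to.

Now reforge the weak link, which is counting the whole charge as serving substrate. Quench and dormancy together take partner at 0.00285 s⁻¹, against 0.0140 s⁻¹ for substrate, so 16.9% of it goes astray at the start. Hold that starting share over the whole charge, as an estimate: that leaves 0.623 M usable, and the share becomes 24.6%. The demand at that share is 0.623 M, which just matches the usable partner, so stand on about 24.6% of the substrate as target in south-east.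

The forecast, stepped by hand, ranks south-east > north-east > north-west > north, with 11.7% for north-west, 10% for north, 19.9% for south-east and 17.2% for north-east. Its ground is “High partner concentration while A is present therefore favours target.” My south-east figure stands above its range, which tops out at 21.5%.

The simulation gives south-east > north-east > north-west > north, with 12.8%, 9.98%, 20.6% and 17.5% in the same order of set-ups as the forecast listed them, each inside the forecast's range. South-east keeps 9.1% of its substrate, so the share of converted substrate reaching target reads 22.7%. Through the crossing concentration that reads as an effective [coupling partner] of 0.280 M over the run, below my mean of 0.311 M. Take the neighbouring south-east flask charged with 0.45 M of coupling partner. Its usable partner is 0.374 M, its share 16.4%, and its conversion 64.3%, which reckons 10.5% target with 35.7% of the substrate left. That flask gives 34% of its substrate left and 8.49% target.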